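## Retrosynthetic overview

1. The target is opened at the 1,10-oxirane (last step, peracid on the only electron-rich alkene) and at the C3 isovalerate; C3–OH comes from a catalyst-controlled reduction of a macrocyclic enone.
2. The ten-membered ring is disconnected at C3–C4: CrCl2/NiCl2 (Nozaki–Hiyama–Kishi) closure of a Z-vinyl iodide onto an aldehyde.
3. The C7–C8 bond and the α-methylene lactone come from a zinc Barbier reaction of an achiral β,γ-unsaturated aldehyde with a 3-(bromomethyl)butenolide; this gives the 8-epi alcohol, so C8 is inverted by Mitsunobu esterification with the epoxy acid.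
4. The bromobutenolide derives from an achiral α-chloro ynone: ketoreductase reduction sets C6, then ylide homologation, hydroalumination–iodination and ring-closing metathesis. The aldehyde comes from Zr-catalysed carboalumination; the epoxy acid from Sharpless epoxidation of tiglyl alcohol.
5. Ring order: side-chain oxirane → butenolide (becomes the α-methylene-γ-lactone in the Barbier step) → ten-membered carbocycle → 1,10-oxirane.

Assumption: macrocycles are named with germacrane numbering (ring C1–C10, lactone carbons C11–C13 on C7, methyl C14 on C10, methyl C15 on C4), and the same atom numbers are used when positions of acyclic precursors are discussed.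

## Route

**Step 1**
Reactants: 1 (2E)-2-methylbut-2-enoic acid (tiglic acid)
Product: 2 (2E)-2-methylbut-2-en-1-ol
Conditions: LiAlH4, Et2O, 0 °C to rt
Reagents that add atoms: none
Why: Hydride reduction of the conjugated acid gives the allylic alcohol and leaves the E geometry untouched.

**Step 2**
Reactants: 2 (2E)-2-methylbut-2-en-1-ol
Product: 3 [(2R,3R)-2,3-dimethyloxiran-2-yl]methanol
Conditions: Ti(OiPr)4 (10 mol%), D-(−)-diethyl tartrate (12 mol%), t-BuOOH, 4 Å MS, CH2Cl2, −20 °C
Reagents that add atoms: tert-butyl hydroperoxide, CC(C)(C)OO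
Why: Sharpless asymmetric epoxidation, in which the titanium–D-tartrate catalyst delivers oxygen to one face of the E-allylic alcohol and so sets both oxirane stereocentres from an achiral alkene.

**Step 3**
Reactants: 3 [(2R,3R)-2,3-dimethyloxiran-2-yl]methanol
Product: 5 (2S,3R)-2,3-dimethyloxirane-2-carboxylic acid, via epoxy aldehyde 4 (not isolated)
Conditions: TEMPO (20 mol%), PhI(OAc)2 (2.2 equiv), MeCN/H2O 1:1, rt
Reagents that add atoms: water, O
Why: Oxoammonium (TEMPO) oxidation of the primary alcohol through the aldehyde hydrate leaves the oxirane intact; the C2 descriptor changes from R to S only through CIP priorities.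

**Step 4**
Reactants: 6 tert-butyl(but-3-yn-1-yloxy)dimethylsilane; 7 oxirane
Product: 10 (3E)-6-{[tert-butyl(dimethyl)silyl]oxy}-4-methylhex-3-en-1-ol, via alkenylalane 8 (not isolated), via lithium alanate 9 (not isolated)
Conditions: AlMe3, Cp2ZrCl2 (25 mol%), CH2Cl2, 0 °C to rt; evaporate; n-BuLi, THF/hexane, −78 °C; then oxirane, −78 °C to rt
Reagents that add atoms: trimethylaluminium, C[Al](C)C
Why: Negishi zirconium-catalysed syn-carboalumination places methyl and aluminium cis, fixing the E-trisubstituted alkene (future C1=C10), and the derived alanate opens oxirane with retention of alkene geometry.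

**Step 5**
Reactants: 10 (3E)-6-{[tert-butyl(dimethyl)silyl]oxy}-4-methylhex-3-en-1-ol
Product: 11 tert-butyl{[(3E)-6-[(4-methoxyphenyl)methoxy]-3-methylhex-3-en-1-yl]oxy}dimethylsilane
Conditions: NaH, 4-methoxybenzyl chloride, Bu4NI (cat.), THF/DMF, 0 °C to rt
Reagents that add atoms: 4-methoxybenzyl chloride, COc1ccc(CCl)cc1
Why: Williamson etherification protects the future C3 oxygen as an ether that is later removable oxidatively under neutral conditions.

**Step 6**
Reactants: 11 tert-butyl{[(3E)-6-[(4-methoxyphenyl)methoxy]-3-methylhex-3-en-1-yl]oxy}dimethylsilane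
Product: 12 (3E)-6-[(4-methoxyphenyl)methoxy]-3-methylhex-3-en-1-ol
Conditions: Bu4NF, THF, 0 °C to rt
Reagents that add atoms: none
Why: Fluoride-mediated desilylation frees only the future C8 hydroxyl, since the benzyl-type ether is inert to fluoride.

**Step 7**
Reactants: 12 (3E)-6-[(4-methoxyphenyl)methoxy]-3-methylhex-3-en-1-ol
Product: 13 (3E)-6-[(4-methoxyphenyl)methoxy]-3-methylhex-3-enal
Conditions: Dess–Martin periodinane, NaHCO3, CH2Cl2, 0 °C; used crude
Reagents that add atoms: none
Why: Dess–Martin oxidation under buffered, base-free conditions gives the β,γ-unsaturated aldehyde without moving the alkene into conjugation.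

**Step 8**
Reactants: 14 2-chloro-N-methoxy-N-methylacetamide; 15 bromo(prop-1-yn-1-yl)magnesium
Product: 16 1-chloropent-3-yn-2-one
Conditions: THF, −20 to 0 °C; cold aq HCl quench
Reagents that add atoms: none
Why: Weinreb ketone synthesis, in which the chelated tetrahedral intermediate stops the alkynyl Grignard addition at the ketone stage.

**Step 9**
Reactants: 16 1-chloropent-3-yn-2-one
Product: 17 (2R)-1-chloropent-3-yn-2-ol
Conditions: ketoreductase (NADPH-dependent alcohol dehydrogenase, (R)-alcohol-forming, chosen from a screening panel), NADP+ (cat.), i-PrOH, phosphate buffer pH 7, 30 °C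
Reagents that add atoms: none
Why: Enzymatic carbonyl reduction by a ketoreductase delivers hydride to one face of the achiral ketone and sets the first stereocentre (future C6); α-halo alkynyl ketones are good substrates for this enzyme class.

**Step 10**
Reactants: 17 (2R)-1-chloropent-3-yn-2-ol
Product: 19 (3S)-hex-1-en-4-yn-3-ol, via alkynyl oxirane 18 (not isolated)
Conditions: Me3S+ I− (4 equiv), n-BuLi (3.9 equiv), THF, −20 °C to rt
Reagents that add atoms: trimethylsulfonium iodide, C[S+](C)C.[I-]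
Why: Intramolecular Williamson closure of the chlorohydrin followed by sulfonium-ylide opening and elimination (epoxide-to-allylic-alcohol homologation) adds the vinyl carbon without touching the carbinol stereocentre.

**Step 11**
Reactants: 19 (3S)-hex-1-en-4-yn-3-ol
Product: 21 (3S,4Z)-5-iodohexa-1,4-dien-3-ol, via cyclic alkenylalanate 20 (not isolated)
Conditions: NaAlH2(OCH2CH2OMe)2, THF, 0 °C to rt; then I2, −78 °C
Reagents that add atoms: iodine, II
Why: Hydroxyl-directed trans-hydroalumination puts aluminium on the distal alkyne carbon cis to the carbinol carbon, and iodinolysis with retention gives the Z-vinyl iodide (future C4=C5 geometry).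

**Step 12**
Reactants: 21 (3S,4Z)-5-iodohexa-1,4-dien-3-ol; 22 2-(bromomethyl)prop-2-enoic acid
Product: 23 (3S,4Z)-5-iodohexa-1,4-dien-3-yl 2-(bromomethyl)prop-2-enoate
Conditions: DCC, DMAP (5 mol%), CH2Cl2, 0 °C
Reagents that add atoms: none
Why: Steglich esterification under neutral conditions acylates the acid-sensitive bis-allylic alcohol with retention at the carbinol carbon.

**Step 13**
Reactants: 23 (3S,4Z)-5-iodohexa-1,4-dien-3-yl 2-(bromomethyl)prop-2-enoate
Product: 24 (5S)-3-(bromomethyl)-5-[(1Z)-2-iodoprop-1-en-1-yl]furan-2(5H)-one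
Conditions: RuCl2(=CHPh)(H2IMes)(PCy3) (second-generation Grubbs catalyst, 5 mol%), 1,4-benzoquinone (10 mol%), toluene, 80 °C, 5 mM
Reagents that add atoms: none
Why: Ring-closing metathesis between the vinyl group and the acrylate closes the butenolide with loss of ethene, while the trisubstituted iodoalkene is inert to the ruthenium carbene.

**Step 14**
Reactants: 13 (3E)-6-[(4-methoxyphenyl)methoxy]-3-methylhex-3-enal; 24 (5S)-3-(bromomethyl)-5-[(1Z)-2-iodoprop-1-en-1-yl]furan-2(5H)-one
Product: 25 (4R,5S)-4-[(1S,3E)-1-hydroxy-6-[(4-methoxyphenyl)methoxy]-3-methylhex-3-en-1-yl]-5-[(1Z)-2-iodoprop-1-en-1-yl]-3-methylideneoxolan-2-one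
Conditions: Zn dust, THF/sat. aq NH4Cl, 0 °C to rt
Reagents that add atoms: none
Why: Zinc Barbier allylation (SE2′) adds through C7 anti to the C6 substituent (6,7-trans) via a chair Zimmerman–Traxler transition state (7,8-anti), creating the α-methylene lactone, C7 and the (8S)-carbinol, which is the C8 epimer of the target.

**Step 15**
Reactants: 25 the Barbier alcohol named in step 14; 5 (2S,3R)-2,3-dimethyloxirane-2-carboxylic acid
Product: 26 (1R,3E)-1-[(2S,3R)-2-[(1Z)-2-iodoprop-1-en-1-yl]-4-methylidene-5-oxooxolan-3-yl]-6-[(4-methoxyphenyl)methoxy]-3-methylhex-3-en-1-yl (2S,3R)-2,3-dimethyloxirane-2-carboxylate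
Conditions: PPh3, DIAD (betaine preformed), toluene, 0 °C to rt
Reagents that add atoms: none
Why: Mitsunobu esterification, in which SN2 displacement of the oxyphosphonium by the carboxylate inverts C8 to the required 8R configuration and installs the side-chain ester in the same step.

**Step 16**
Reactants: 26 the ester named in step 15
Product: 27 (1R,3E)-6-hydroxy-1-[(2S,3R)-2-[(1Z)-2-iodoprop-1-en-1-yl]-4-methylidene-5-oxooxolan-3-yl]-3-methylhex-3-en-1-yl (2S,3R)-2,3-dimethyloxirane-2-carboxylate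
Conditions: DDQ, CH2Cl2/pH 7 buffer, 0 °C
Reagents that add atoms: none
Why: Oxidative cleavage of the electron-rich 4-methoxybenzyl ether frees the C3 hydroxyl under neutral conditions that spare the lactone, the oxirane ester and the vinyl iodide.

**Step 17**
Reactants: 27 the primary alcohol named in step 16
Product: 28 (1R,3E)-1-[(2S,3R)-2-[(1Z)-2-iodoprop-1-en-1-yl]-4-methylidene-5-oxooxolan-3-yl]-3-methyl-6-oxohex-3-en-1-yl (2S,3R)-2,3-dimethyloxirane-2-carboxylate
Conditions: Dess–Martin periodinane, NaHCO3, CH2Cl2, 0 °C; used crude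
Reagents that add atoms: none
Why: Dess–Martin oxidation gives the β,γ-unsaturated C3 aldehyde without base, so neither the alkene nor the lactone stereocentres are disturbed.

**Step 18**
Reactants: 28 the iodo aldehyde named in step 17
Product: 29 (3RS,6R,7R,8R)-3-hydroxy-8-{[(2S,3R)-2,3-dimethyloxiran-2-yl]carbonyloxy}germacra-1(10)E,4Z,11(13)-trien-12,6-olide
Conditions: CrCl2 (10 equiv), NiCl2 (2 mol%), DMSO, 2 mM, rt
Reagents that add atoms: none
Why: Intramolecular Nozaki–Hiyama–Kishi reaction, in which the alkenylchromium formed with retention of the Z geometry adds chemoselectively to the aldehyde at high dilution and closes the ten-membered ring; the C3 configuration is not relied on.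

**Step 19**
Reactants: 29 the macrocyclic allylic alcohol named in step 18
Product: 30 (6R,7R,8R)-8-{[(2S,3R)-2,3-dimethyloxiran-2-yl]carbonyloxy}-3-oxogermacra-1(10)E,4Z,11(13)-trien-12,6-olide
Conditions: Dess–Martin periodinane, NaHCO3, CH2Cl2, 0 °C to rt
Reagents that add atoms: none
Why: Dess–Martin oxidation of the allylic alcohol converges both C3 epimers on one Z-enone.

**Step 20**
Reactants: 30 the macrocyclic enone named in step 19
Product: 31 (3S,6R,7R,8R)-3-hydroxy-8-{[(2S,3R)-2,3-dimethyloxiran-2-yl]carbonyloxy}germacra-1(10)E,4Z,11(13)-trien-12,6-olide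
Conditions: (R)-2-methyl-CBS-oxazaborolidine (0.5 equiv), catecholborane, toluene, −78 °C
Reagents that add atoms: none
Why: Corey–Bakshi–Shibata reduction, in which the (R)-oxazaborolidine treats the α-methylalkenyl arm as the large group and delivers hydride 1,2 to give the (3S)-allylic alcohol under catalyst control.

**Step 21**
Reactants: 31 the (3S)-alcohol named in step 20; 32 3-methylbutanoic anhydride
Product: 33 (3S,6R,7R,8R)-3-(3-methylbutanoyloxy)-8-{[(2S,3R)-2,3-dimethyloxiran-2-yl]carbonyloxy}germacra-1(10)E,4Z,11(13)-trien-12,6-olide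
Conditions: DMAP (cat.), pyridine, CH2Cl2, 0 °C
Reagents that add atoms: none
Why: DMAP-catalysed acylation of the only free hydroxyl proceeds with retention at C3.

**Step 22**
Reactants: 33 the diester named in step 21
Product: 34 (1R,3S,6R,7R,8R,10R)-1,10-epoxy-3-(3-methylbutanoyloxy)-8-{[(2S,3R)-2,3-dimethyloxiran-2-yl]carbonyloxy}germacra-4Z,11(13)-dien-12,6-olide (CNP0167461.3)
Conditions: mCPBA, NaHCO3, CH2Cl2, 0 °C
Reagents that add atoms: 3-chloroperoxybenzoic acid, O=C(OO)c1cccc(Cl)c1
Why: Prilezhaev epoxidation attacks the only electron-rich alkene (C4=C5 is flanked by two acyloxy carbons, C11=C13 is conjugated) from the exposed outer face of the E-1(10) double bond, which by analogy with related germacranolides is expected to give the 1β,10α (1R,10R) oxide.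

## Compound list

1 | (2E)-2-methylbut-2-enoic acid | C/C=C(\C)C(=O)O | starting material
2 | (2E)-2-methylbut-2-en-1-ol | C/C=C(\C)CO | intermediate
3 | [(2R,3R)-2,3-dimethyloxiran-2-yl]methanol | OC[C@@]1(C)O[C@@H]1C | intermediate
4 | (2S,3R)-2,3-dimethyloxirane-2-carbaldehyde | O=C[C@@]1(C)O[C@@H]1C | intermediate
5 | (2S,3R)-2,3-dimethyloxirane-2-carboxylic acid | OC(=O)[C@@]1(C)O[C@@H]1C | intermediate
6 | tert-butyl(but-3-yn-1-yloxy)dimethylsilane | C#CCCO[Si](C)(C)C(C)(C)C | starting material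
7 | oxirane | C1CO1 | starting material
8 | [(1E)-4-{[tert-butyl(dimethyl)silyl]oxy}-2-methylbut-1-en-1-yl]dimethylalane | C[Al](C)/C=C(\C)CCO[Si](C)(C)C(C)(C)C | intermediate
9 | lithium butyl[(1E)-4-{[tert-butyl(dimethyl)silyl]oxy}-2-methylbut-1-en-1-yl]dimethylaluminate | [Li+].CCCC[Al-](C)(C)/C=C(\C)CCO[Si](C)(C)C(C)(C)C | intermediate
10 | (3E)-6-{[tert-butyl(dimethyl)silyl]oxy}-4-methylhex-3-en-1-ol | OCC/C=C(\C)CCO[Si](C)(C)C(C)(C)C | intermediate
11 | tert-butyl{[(3E)-6-[(4-methoxyphenyl)methoxy]-3-methylhex-3-en-1-yl]oxy}dimethylsilane | COc1ccc(COCC/C=C(\C)CCO[Si](C)(C)C(C)(C)C)cc1 | intermediate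
12 | (3E)-6-[(4-methoxyphenyl)methoxy]-3-methylhex-3-en-1-ol | COc1ccc(COCC/C=C(\C)CCO)cc1 | intermediate
13 | (3E)-6-[(4-methoxyphenyl)methoxy]-3-methylhex-3-enal | COc1ccc(COCC/C=C(\C)CC=O)cc1 | intermediate
14 | 2-chloro-N-methoxy-N-methylacetamide | CON(C)C(=O)CCl | starting material
15 | bromo(prop-1-yn-1-yl)magnesium | CC#C[Mg]Br | starting material
16 | 1-chloropent-3-yn-2-one | CC#CC(=O)CCl | intermediate
17 | (2R)-1-chloropent-3-yn-2-ol | CC#C[C@@H](O)CCl | intermediate
18 | (2R)-2-(prop-1-yn-1-yl)oxirane | CC#C[C@@H]1CO1 | intermediate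
19 | (3S)-hex-1-en-4-yn-3-ol | C=C[C@@H](C#CC)O | intermediate
20 | sodium (5S)-5-ethenyl-2,2-bis(2-methoxyethoxy)-3-methyl-2,5-dihydro-1,2-oxaaluminol-2-uide | [Na+].COCCO[Al-]1(OCCOC)O[C@@H](C=C)C=C1C | intermediate
21 | (3S,4Z)-5-iodohexa-1,4-dien-3-ol | C=C[C@@H](/C=C(/C)I)O | intermediate
22 | 2-(bromomethyl)prop-2-enoic acid | C=C(CBr)C(=O)O | starting material
23 | (3S,4Z)-5-iodohexa-1,4-dien-3-yl 2-(bromomethyl)prop-2-enoate | C=C[C@@H](/C=C(/C)I)OC(=O)C(=C)CBr | intermediate
24 | (5S)-3-(bromomethyl)-5-[(1Z)-2-iodoprop-1-en-1-yl]furan-2(5H)-one | BrCC1=C[C@@H](/C=C(/C)I)OC1=O | intermediate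
25 | (4R,5S)-4-[(1S,3E)-1-hydroxy-6-[(4-methoxyphenyl)methoxy]-3-methylhex-3-en-1-yl]-5-[(1Z)-2-iodoprop-1-en-1-yl]-3-methylideneoxolan-2-one | C=C1C(=O)O[C@H](/C=C(/C)I)[C@H]1[C@@H](O)C/C(C)=C/CCOCc2ccc(OC)cc2 | intermediate
26 | (1R,3E)-1-[(2S,3R)-2-[(1Z)-2-iodoprop-1-en-1-yl]-4-methylidene-5-oxooxolan-3-yl]-6-[(4-methoxyphenyl)methoxy]-3-methylhex-3-en-1-yl (2S,3R)-2,3-dimethyloxirane-2-carboxylate | C=C1C(=O)O[C@H](/C=C(/C)I)[C@H]1[C@H](OC(=O)[C@@]3(C)O[C@@H]3C)C/C(C)=C/CCOCc2ccc(OC)cc2 | intermediate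
27 | (1R,3E)-6-hydroxy-1-[(2S,3R)-2-[(1Z)-2-iodoprop-1-en-1-yl]-4-methylidene-5-oxooxolan-3-yl]-3-methylhex-3-en-1-yl (2S,3R)-2,3-dimethyloxirane-2-carboxylate | C=C1C(=O)O[C@H](/C=C(/C)I)[C@H]1[C@H](OC(=O)[C@@]3(C)O[C@@H]3C)C/C(C)=C/CCO | intermediate
28 | (1R,3E)-1-[(2S,3R)-2-[(1Z)-2-iodoprop-1-en-1-yl]-4-methylidene-5-oxooxolan-3-yl]-3-methyl-6-oxohex-3-en-1-yl (2S,3R)-2,3-dimethyloxirane-2-carboxylate | C=C1C(=O)O[C@H](/C=C(/C)I)[C@H]1[C@H](OC(=O)[C@@]3(C)O[C@@H]3C)C/C(C)=C/CC=O | intermediate
29 | (3RS,6R,7R,8R)-3-hydroxy-8-{[(2S,3R)-2,3-dimethyloxiran-2-yl]carbonyloxy}germacra-1(10)E,4Z,11(13)-trien-12,6-olide | C=C1C(=O)O[C@@H]2/C=C(/C)C(O)C/C=C(\C)C[C@@H](OC(=O)[C@@]3(C)O[C@@H]3C)[C@@H]12 | intermediate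
30 | (6R,7R,8R)-8-{[(2S,3R)-2,3-dimethyloxiran-2-yl]carbonyloxy}-3-oxogermacra-1(10)E,4Z,11(13)-trien-12,6-olide | C=C1C(=O)O[C@@H]2/C=C(/C)C(=O)C/C=C(\C)C[C@@H](OC(=O)[C@@]3(C)O[C@@H]3C)[C@@H]12 | intermediate
31 | (3S,6R,7R,8R)-3-hydroxy-8-{[(2S,3R)-2,3-dimethyloxiran-2-yl]carbonyloxy}germacra-1(10)E,4Z,11(13)-trien-12,6-olide | C=C1C(=O)O[C@@H]2/C=C(/C)[C@@H](O)C/C=C(\C)C[C@@H](OC(=O)[C@@]3(C)O[C@@H]3C)[C@@H]12 | intermediate
32 | 3-methylbutanoic anhydride | CC(C)CC(=O)OC(=O)CC(C)C | starting material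
33 | (3S,6R,7R,8R)-3-(3-methylbutanoyloxy)-8-{[(2S,3R)-2,3-dimethyloxiran-2-yl]carbonyloxy}germacra-1(10)E,4Z,11(13)-trien-12,6-olide | C=C1C(=O)O[C@@H]2/C=C(/C)[C@@H](OC(=O)CC(C)C)C/C=C(\C)C[C@@H](OC(=O)[C@@]3(C)O[C@@H]3C)[C@@H]12 | intermediate
34 | (1R,3S,6R,7R,8R,10R)-1,10-epoxy-3-(3-methylbutanoyloxy)-8-{[(2S,3R)-2,3-dimethyloxiran-2-yl]carbonyloxy}germacra-4Z,11(13)-dien-12,6-olide (CNP0167461.3) | C=C1C(=O)O[C@@H]2/C=C(/C)[C@@H](OC(=O)CC(C)C)C[C@H]3O[C@]3(C)C[C@@H](OC(=O)[C@@]3(C)O[C@@H]3C)[C@@H]12 | target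

## Step count and risk

Total: 22 steps. Longest linear sequence: 15 steps (steps 8–22, from 14 and 15 to 34).

The three steps most likely to fail:

**Step 15 (Mitsunobu inversion at C8 with the epoxy acid).** The alcohol is α-branched and homoallylic, so elimination is possible, and PPh3 can add to the α-methylene lactone. The fallback separates inversion from acylation. It sets out from 25: Mitsunobu reaction with chloroacetic acid (PPh3, DIAD, toluene), the most reliable acid for hindered secondary alcohols, gives the inverted (8R)-chloroacetate F1. Thiourea and NaHCO3 in EtOH/THF at 40 °C remove the chloroacetyl group without base strong enough to open the lactone and give the (8R)-alcohol F2. Steglich esterification of F2 with acid 5 (DCC, DMAP, CH2Cl2, 0 °C) proceeds with retention and comes back to the route at 26.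

**Step 18 (Nozaki–Hiyama–Kishi closure of the ten-membered ring).** Risks are oligomerisation, isomerisation of the β,γ-unsaturated aldehyde, and attack of divalent chromium on the α,β-epoxy ester. The fallback closes the ring before the epoxy ester is introduced and uses no protecting group at C8. It sets out from 25: DDQ (CH2Cl2/pH 7 buffer) gives the (8S)-diol F3. TEMPO/PhI(OAc)2 in CH2Cl2 oxidises only the primary hydroxyl to the hydroxy aldehyde F4. CrCl2/NiCl2 in DMSO at 2 mM closes the ring to the macrocyclic 3,8-diol F5. MnO2 in CH2Cl2 oxidises only the allylic C3 hydroxyl to the 8-hydroxy enone F6. Mitsunobu esterification of F6 with acid 5 (PPh3, DIAD, toluene) inverts C8 and comes back to the route at 30.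

**Step 22 (facial selectivity of the last epoxidation).** The outcome is substrate-controlled and rests on analogy; the peracid might deliver oxygen to the other face of the 1(10)-alkene. The fallback reaches the oxide of the opposite face by a two-step anti addition–closure. It sets out from 33: NBS in THF/H2O at 0 °C forms the bromonium ion on the face the peracid prefers, and water opens it at the tertiary C10 from the other face to give the (1S,10R)-bromohydrin F7. The electron-poor 4,5-alkene is a weak transannular participant. Ag2O in THF then closes the C10 alkoxide onto C1 with inversion, placing the oxirane oxygen on the face opposite to direct peracid attack, and comes back to the route at 34.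

## Further compounds

F1 | step 15 | (1R,3E)-1-[(2S,3R)-2-[(1Z)-2-iodoprop-1-en-1-yl]-4-methylidene-5-oxooxolan-3-yl]-6-[(4-methoxyphenyl)methoxy]-3-methylhex-3-en-1-yl 2-chloroacetate | C=C1C(=O)O[C@H](/C=C(/C)I)[C@H]1[C@H](OC(=O)CCl)C/C(C)=C/CCOCc2ccc(OC)cc2
F2 | step 15 | (4R,5S)-4-[(1R,3E)-1-hydroxy-6-[(4-methoxyphenyl)methoxy]-3-methylhex-3-en-1-yl]-5-[(1Z)-2-iodoprop-1-en-1-yl]-3-methylideneoxolan-2-one | C=C1C(=O)O[C@H](/C=C(/C)I)[C@H]1[C@H](O)C/C(C)=C/CCOCc2ccc(OC)cc2
F3 | step 18 | (4R,5S)-4-[(1S,3E)-1,6-dihydroxy-3-methylhex-3-en-1-yl]-5-[(1Z)-2-iodoprop-1-en-1-yl]-3-methylideneoxolan-2-one | C=C1C(=O)O[C@H](/C=C(/C)I)[C@H]1[C@@H](O)C/C(C)=C/CCO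
F4 | step 18 | (3E,6S)-6-hydroxy-6-[(2S,3R)-2-[(1Z)-2-iodoprop-1-en-1-yl]-4-methylidene-5-oxooxolan-3-yl]-4-methylhex-3-enal | C=C1C(=O)O[C@H](/C=C(/C)I)[C@H]1[C@@H](O)C/C(C)=C/CC=O
F5 | step 18 | (3RS,6R,7R,8S)-3,8-dihydroxygermacra-1(10)E,4Z,11(13)-trien-12,6-olide | C=C1C(=O)O[C@@H]2/C=C(/C)C(O)C/C=C(\C)C[C@H](O)[C@@H]12
F6 | step 18 | (6R,7R,8S)-8-hydroxy-3-oxogermacra-1(10)E,4Z,11(13)-trien-12,6-olide | C=C1C(=O)O[C@@H]2/C=C(/C)C(=O)C/C=C(\C)C[C@H](O)[C@@H]12
F7 | step 22 | (1S,3S,6R,7R,8R,10R)-1-bromo-10-hydroxy-3-(3-methylbutanoyloxy)-8-{[(2S,3R)-2,3-dimethyloxiran-2-yl]carbonyloxy}germacra-4Z,11(13)-dien-12,6-olide | C=C1C(=O)O[C@@H]2/C=C(/C)[C@@H](OC(=O)CC(C)C)C[C@H](Br)[C@](C)(O)C[C@@H](OC(=O)[C@@]3(C)O[C@@H]3C)[C@@H]12
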